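The numbers in the tables are calculated from invented constants; noise was put on by code.

Read the flasks at 1.4 h and again at 4.4 h, and the order they suggest changes.

| setting | south-west | north-east | west | north-west | east |
|---|---|---|---|---|---|
| starting material | 120 mM | 72.0 mM | 240 mM | 120 mM | 48.0 mM |
| target |  |  |  | 36.0 mM |  |
| time |  |  |  |  | 19 h |

| run | time / h | [target] / mM |
|---|---|---|
| south-west run | 1.4 | 2.7 |
| south-west run | 4.4 | 13.7 |
| south-west run | 8.4 | 27.9 |
| south-west run | 13 | 44.4 |
| south-west run | 19 | 52.4 |
| north-east run | 1.4 | 1.5 |
| north-east run | 4.4 | 6.1 |
| north-east run | 8.4 | 11.6 |
| north-east run | 13 | 19.0 |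
| north-east run | 19 | 23.9 |
| west run | 1.4 | 5.9 |
| west run | 4.4 | 38.8 |
| west run | 8.4 | 96.5 |
| west run | 13 | 133.9 |
| west run | 19 | 129.2 |
| north-west run | 1.4 | 43.3 |
| north-west run | 4.4 | 62.6 |
| north-west run | 8.4 | 76.6 |
| north-west run | 13 | 81.1 |
| north-west run | 19 | 70.3 |

(standard deviation of a reading: 1 mM)

* how the opening rate goes with [starting material] round the charge of the south-west run: the exponent of the rate at two percent of starting material gone to target (one fixed amount of target, the same in the runs compared)
* target in the east run at 19 h, as a share of the starting material charged

- Overall: starting material -> target.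
- Constant volume, constant temperature.
- An order is taken over about fifteen percent of the charge, up and down.

Two chemists dispute the first question. Both see the north-west run, charged with target, gain 5.21 mM h⁻¹ on average up to 1.4 h. That is faster than the 1.93 mM h⁻¹ of the south-west run, which has the same charge of starting material. So target seems to speed its own formation (autocatalysis).

The first chemist trusts the later readings, which stand well above the scatter. The west run against the north-east run at 4.4 h gives a slope of 1.54. The forecast is this chemist's, with an order below that slope: order 1.3 and east yield 26%, in its words “I take about 1.3 at 2.4 mM target”.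

The second chemist answers that the order asked belongs at 2.40 mM of target. The south-west run holds 2.7 mM at 1.4 h, but 13.7 mM at 4.4 h. The west run against the north-east run at 1.4 h gives 1.14, less steep than the later slope. This is the opening slope: the logarithm of the ratio of two early readings taken at one time, over the logarithm of the ratio of their charges. It is a weak reading, since 1.5 mM carries a scatter of 1 mM. Still, this chemist commits to it, and accepts the forecast's east yield.

The flask gives order 1.1 and east yield 26.4%. The forecast's order is too high; its yield is within the margin.

    2 starting material ⇌ intermediate + starting material (1.760 M⁻¹ h⁻¹, 8.100 M⁻¹ h⁻¹)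
    intermediate → target (0.1649 h⁻¹)
    target → decomposed product (0.05544 h⁻¹)
    starting material + target → 2 target (1.508 M⁻¹ h⁻¹)

The opening slope read at 1.4 h, 1.14, applied to the south-west rate of 2.7 mM h⁻¹, gives 1.52 mM h⁻¹ for the north-east run, whose rate at the same amount of target is 1.5 mM h⁻¹. The steeper 1.54 keeps its place as a description of the amounts read at 4.4 h. In the east run, the path from target to decomposed product holds the yield down: at 19 h the run gives 26.4%, and 45.7% with that path taken away.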